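**Plan**

- Retrosynthesis: the carbinol is taken back to a ketone. The CH2–CH2 bond between the ketone α-carbon and the allylic CH2 on the methyl-bearing carbon of the Z-alkene is then cut (enolate plus allylic chloride, with an allyl ester on the α-carbon as a removable activating group). Next come the enoate C=C (phosphonate plus arylacetaldehyde), the ArO–C(CH3)2 bond and the Z-alkene (ylide plus α-silyloxy ketone).
- Enabling feature: in the 14-membered ring the carbinol carbon lies between the quaternary O–C(CH3)2 carbon, which cannot enolise, and a CH2 whose neighbour is the allylic CH2 of the Z-trisubstituted alkene. At the ketone level only one enolate exists, and it is the one needed.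
- Forward: hydroquinone gives the arylacetaldehyde by O-allylation, silylation, Claisen rearrangement, O-alkylation with tert-butyl 2-bromoisobutyrate and ozonolysis. A Z-selective Wittig reaction and a phosphonoacetate alkylation give the side-chain phosphonate, and olefination joins the two.
- The tert-butyl ester is then converted into an allyl β-ketoester and the allylic silyl ether into the chloride. The intramolecular C-alkylation is the only ring closure of the route (the 14-membered ring; the benzene ring comes from hydroquinone).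
- Stereochemistry: the Z-alkene comes from the Wittig step and the E-enoate from the phosphonate olefination. The single stereocentre (R) comes from an oxazaborolidine-catalysed reduction of the macrocyclic ketone after the allyl ester has been removed; hydroxide finally frees phenol and acid.

Key step: step 16

Remark: the acetal carbon of the tetrahydropyranyl group and the ester-bearing ring carbon formed in the ring closure are carried as both configurations, since each is removed again (steps 8 and 17); Mg(O2CCH2CO2CH2CH=CH2)2 is assumed to be made beforehand from allyl hydrogen malonate and Mg(OEt)2.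

**Route**

Step 1
Reactants: 1 hydroquinone; 2 allyl bromide
Product: 3 4-(allyloxy)phenol
Conditions: K2CO3, acetone, reflux (1 in threefold excess)
Reagents that add atoms: none
Why: Williamson ether synthesis on the phenoxide, in which the excess of the symmetrical diol should keep bis-allylation low and the unreacted hydroquinone is removed by aqueous washing.

Step 2
Reactants: 3 4-(allyloxy)phenol
Product: 4 [4-(allyloxy)phenoxy]triisopropylsilane
Conditions: TIPSCl, imidazole, DMF, 0 °C → rt
Reagents that add atoms: triisopropylsilyl chloride, CC(C)[Si](Cl)(C(C)C)C(C)C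
Why: Imidazole-promoted silylation of the phenol; the triisopropylsilyl aryl ether is chosen because it should survive heat, anhydrous carbonate and the acidic steps ahead and yet fall to hydroxide at the end.

Step 3
Reactants: 4 [4-(allyloxy)phenoxy]triisopropylsilane
Product: 5 2-allyl-4-(triisopropylsilyloxy)phenol
Conditions: PhNEt2, 195 °C, argon
Reagents that add atoms: none
Why: Aromatic Claisen rearrangement ([3,3]-sigmatropic shift followed by tautomerisation); it can only deliver the allyl group to the position ortho to the oxygen that becomes the free phenol, which fixes the substitution pattern of the arene without a selectivity question.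

Step 4
Reactants: 5 2-allyl-4-(triisopropylsilyloxy)phenol; 6 tert-butyl 2-bromo-2-methylpropanoate
Product: 7 tert-butyl 2-[2-allyl-4-(triisopropylsilyloxy)phenoxy]-2-methylpropanoate
Conditions: Cs2CO3, MeCN, 4 Å molecular sieves, 70 °C (6 in excess)
Reagents that add atoms: none
Why: O-alkylation of the cesium phenoxide with a tertiary α-bromo ester, the standard entry to aryloxyisobutyrates; the tert-butyl ester is used so that this carboxyl group can later be freed without touching a methyl ester.

Step 5
Reactants: 7 tert-butyl 2-[2-allyl-4-(triisopropylsilyloxy)phenoxy]-2-methylpropanoate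
Product: 9 tert-butyl 2-methyl-2-[2-(2-oxoethyl)-4-(triisopropylsilyloxy)phenoxy]propanoate, via ozonide 8 (not isolated)
Conditions: O3, CH2Cl2, −78 °C (Sudan Red 7B as end-point indicator); PPh3, −78 °C → rt
Reagents that add atoms: ozone, [O-][O+]=O
Why: Ozonolysis with reductive work-up of the only C=C bond in the molecule, the indicator dye guarding the electron-rich arene against over-oxidation; the arylacetaldehyde is to be used at once.

Step 6
Reactants: 10 2-(3-bromopropoxy)tetrahydro-2H-pyran
Product: 11 triphenyl[3-(tetrahydro-2H-pyran-2-yloxy)propyl]phosphonium bromide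
Conditions: PPh3, K2CO3 (cat.), MeCN, reflux
Reagents that add atoms: triphenylphosphine, c1ccccc1P(c1ccccc1)c1ccccc1
Why: Quaternisation of PPh3 by a primary bromide (SN2), with a trace of carbonate to protect the acetal from adventitious HBr.

Step 7
Reactants: 11 triphenyl[3-(tetrahydro-2H-pyran-2-yloxy)propyl]phosphonium bromide; 12 1-(tert-butyldimethylsilyloxy)propan-2-one
Product: 14 tert-butyldimethyl{[(2Z)-2-methyl-5-(tetrahydro-2H-pyran-2-yloxy)pent-2-en-1-yl]oxy}silane, via phosphorus ylide 13 (not isolated)
Conditions: KN(SiMe3)2, THF, −78 → 0 °C; then 12, −78 °C → rt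
Reagents that add atoms: none
Why: Wittig olefination of an α-silyloxy ketone with an unstabilised ylide under lithium-free conditions, a combination known to give under kinetic control the trisubstituted alkene whose oxygenated CH2 is cis to the ylide-derived chain, that is the Z-allylic ether.

Step 8
Reactants: 14 tert-butyldimethyl{[(2Z)-2-methyl-5-(tetrahydro-2H-pyran-2-yloxy)pent-2-en-1-yl]oxy}silane
Product: 15 (3Z)-5-(tert-butyldimethylsilyloxy)-4-methylpent-3-en-1-ol
Conditions: MgBr2·OEt2, Et2O, rt; aq. NH4Cl
Reagents that add atoms: none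
Why: Chelation-assisted Lewis-acid cleavage of the tetrahydropyranyl acetal, a method known to leave tert-butyldimethylsilyl ethers in place.

Step 9
Reactants: 15 (3Z)-5-(tert-butyldimethylsilyloxy)-4-methylpent-3-en-1-ol
Product: 16 tert-butyl{[(2Z)-5-iodo-2-methylpent-2-en-1-yl]oxy}dimethylsilane
Conditions: I2, PPh3, imidazole, CH2Cl2, 0 °C → rt
Reagents that add atoms: iodine, II
Why: Appel-type iodination (Garegg–Samuelsson conditions), an SN2 displacement of the alkoxyphosphonium at a primary carbon that does not involve the alkene.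

Step 10
Reactants: 16 tert-butyl{[(2Z)-5-iodo-2-methylpent-2-en-1-yl]oxy}dimethylsilane; 17 methyl 2-(diethoxyphosphoryl)acetate
Product: 18 methyl (5Z)-7-(tert-butyldimethylsilyloxy)-2-(diethoxyphosphoryl)-6-methylhept-5-enoate
Conditions: NaH, THF/DMF, 0 °C; then 16, 55 °C (17 in excess)
Reagents that add atoms: none
Why: C-alkylation of the sodium phosphonoacetate with a primary iodide (SN2); the excess of the soft, weakly basic nucleophile should suppress both dialkylation and elimination of the homoallylic iodide.

Step 11
Reactants: 18 methyl (5Z)-7-(tert-butyldimethylsilyloxy)-2-(diethoxyphosphoryl)-6-methylhept-5-enoate; 9 tert-butyl 2-methyl-2-[2-(2-oxoethyl)-4-(triisopropylsilyloxy)phenoxy]propanoate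
Product: 19 methyl (2E)-4-{2-[(1-tert-butoxy-2-methyl-1-oxopropan-2-yl)oxy]-5-(triisopropylsilyloxy)phenyl}-2-[(3Z)-5-(tert-butyldimethylsilyloxy)-4-methylpent-3-en-1-yl]but-2-enoate
Conditions: NaH (slightly less than 18), THF, 0 °C; then 9, −78 → 0 °C
Reagents that add atoms: none
Why: Horner–Wadsworth–Emmons olefination in which the sodium salt of the α-alkylated phosphonoacetate adds reversibly to the unbranched aldehyde and eliminates preferentially through the adduct that places the ester trans to the CH2Ar group, so the E-enoate should predominate; the absence of free base should keep the arylacetaldehyde from enolising and the new double bond from moving into conjugation with the arene.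

Step 12
Reactants: 19 the E-enoate tert-butyl ester of step 11
Product: 21 2-{2-[(2E,6Z)-8-(tert-butyldimethylsilyloxy)-3-(methoxycarbonyl)-7-methylocta-2,6-dien-1-yl]-4-(triisopropylsilyloxy)phenoxy}-2-methylpropanoic acid, via trimethylsilyl ester 20 (not isolated)
Conditions: TMSOTf, 2,6-lutidine, CH2Cl2, 0 °C; then pH 5 aqueous buffer
Reagents that add atoms: none
Why: Silyl-triflate cleavage of a tert-butyl ester (O-silylation, loss of isobutene, hydrolysis of the silyl ester on work-up) under lutidine buffering, conditions that should spare the allylic silyl ether, the aryl silyl ether and the methyl ester where a protic acid would not.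

Step 13
Reactants: 21 the carboxylic acid of step 12
Product: 24 allyl 4-{2-[(2E,6Z)-8-(tert-butyldimethylsilyloxy)-3-(methoxycarbonyl)-7-methylocta-2,6-dien-1-yl]-4-(triisopropylsilyloxy)phenoxy}-4-methyl-3-oxopentanoate, via acyl imidazole 22 (not isolated), via acylmalonic half-ester 23 (not isolated)
Conditions: CDI, THF, rt; then Mg(O2CCH2CO2CH2CH=CH2)2, THF, 45 °C; 1 M HCl, 0 °C
Reagents that add atoms: magnesium bis(allyl malonate), [Mg+2].[O-]C(=O)CC(=O)OCC=C.[O-]C(=O)CC(=O)OCC=C
Why: Masamune–Brooks homologation, a neutral C-acylation of the magnesium malonate half-ester by the acyl imidazole followed by decarboxylation on acidic work-up, which leaves the methyl enoate and both silyl ethers alone.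

Step 14
Reactants: 24 the allyl β-ketoester of step 13
Product: 25 allyl 4-{2-[(2E,6Z)-8-hydroxy-3-(methoxycarbonyl)-7-methylocta-2,6-dien-1-yl]-4-(triisopropylsilyloxy)phenoxy}-4-methyl-3-oxopentanoate
Conditions: AcOH/THF/H2O (3:1:1), rt
Reagents that add atoms: none
Why: Acid-catalysed hydrolysis of a primary alkyl silyl ether, a medium in which aryl triisopropylsilyl ethers are much slower to cleave and in which no transesterification of the β-ketoester can occur.

Step 15
Reactants: 25 the allylic alcohol of step 14
Product: 27 allyl 4-{2-[(2E,6Z)-8-chloro-3-(methoxycarbonyl)-7-methylocta-2,6-dien-1-yl]-4-(triisopropylsilyloxy)phenoxy}-4-methyl-3-oxopentanoate, via allylic mesylate 26 (not isolated)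
Conditions: MsCl, 2,4,6-collidine, LiCl, DMF, 0 °C
Reagents that add atoms: lithium chloride, [Li+].[Cl-]
Why: Collington–Meyers chlorination (mesylation, then SN2 displacement by chloride at the primary allylic carbon), which should proceed without allylic transposition or loss of the Z geometry and with a base too weak to engage the β-ketoester; the chloride is used directly.

Step 16
Reactants: 27 the seco allylic chloride of step 15
Product: 29 macrocyclic allyl β-ketoester (14-membered ring of the target; ketone beside the O–C(CH3)2 carbon; allyl ester on the neighbouring ring CH; methyl ester and aryl silyl ether retained), via allylic iodide 28 (not isolated)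
Conditions: Cs2CO3, CsI, MeCN, 50 °C, syringe-pump addition of 27 (final concentration about 2 mM)
Reagents that add atoms: none
Why: Cs2CO3 removes a proton from the CH2 between the ketone and the allyl ester (the only acidic site, since the other α-carbon of the ketone is the quaternary O–C(CH3)2 carbon and the γ-CH2 of the enoate is far less acidic), CsI turns the allylic chloride into the iodide by Finkelstein exchange, and the carbon of the cesium enolate displaces the halide at the primary allylic CH2 in an intramolecular SN2 reaction. The closest known reaction type is the high-dilution macrocyclisation of malonates and β-ketoesters onto allylic chlorides with Cs2CO3 and CsI. The 14-membered ring closes in the exo-tet mode (14-exo-tet), helped by three rigid elements in the chain (the ortho-disubstituted arene, the E-enoate and the Z-alkene). The ring carbon that carries the allyl ester becomes a stereocentre without control, and both configurations are carried on because step 17 removes it. Carbon over oxygen alkylation should follow from a soft cesium enolate meeting a soft allylic iodide, SN2 over SN2′ from the unhindered primary carbon set against a fully substituted alkene terminus (which would also force a 12-membered ring with a quaternary carbon), and ring closure over oligomerisation from slow addition into dilute solution. The Z-alkene is not part of the reacting centre and should keep its geometry.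

Step 17
Reactants: 29 the macrocyclic allyl β-ketoester of step 16
Product: 31 macrocyclic ketone (14-membered ring of the target with C=O in place of CH(OH); methyl ester; aryl triisopropylsilyl ether), via β-keto acid 30 (not isolated)
Conditions: Pd(PPh3)4 (5 mol %), morpholine, THF, rt → 40 °C
Reagents that add atoms: none
Why: Tsuji–Trost deallylation, in which zerovalent palladium ionises the allyl ester to a π-allyl complex that morpholine intercepts, and the liberated β-keto acid loses CO2 on gentle warming; no other allylic leaving group is present.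

Step 18
Reactants: 31 the macrocyclic ketone of step 17
Product: 32 methyl ester and triisopropylsilyl ether of the target with the (R)-carbinol in place
Conditions: (3aS)-1-methyl-3,3-diphenyltetrahydro-1H,3H-pyrrolo[1,2-c][1,3,2]oxazaborole (20 mol %), catecholborane, toluene, −78 → −40 °C; MeOH quench, pH 7 buffer
Reagents that add atoms: none
Why: Corey–Bakshi–Shibata reduction, in which the ketone binds to the ring boron of the (S)-oxazaborolidine on the side of its small CH2 chain and away from the bulky C(CH3)2OAr group, so that hydride from the nitrogen-bound catecholborane reaches the face that gives the (R)-alcohol (the same sense in which this catalyst turns tert-alkyl methyl ketones into R alcohols); catecholborane at low temperature leaves both alkenes and the ester untouched.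

Step 19
Reactants: 32 the (R)-alcohol of step 18
Product: 33 target
Conditions: LiOH·H2O, THF/MeOH/H2O (degassed), 45 °C; then 1 M HCl to pH 3
Reagents that add atoms: lithium hydroxide, [Li+].[OH-]
Why: Saponification of the methyl enoate together with hydroxide cleavage of the aryl silyl ether in one operation; the carbinol centre has no acidic hydrogen and cannot epimerise, and exclusion of air protects the hydroquinone monoether phenoxide.

**Compound list**

1 | hydroquinone | Oc1ccc(O)cc1 | starting material
2 | allyl bromide | C=CCBr | starting material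
3 | 4-(allyloxy)phenol | C=CCOc1ccc(O)cc1 | intermediate
4 | [4-(allyloxy)phenoxy]triisopropylsilane | C=CCOc1ccc(O[Si](C(C)C)(C(C)C)C(C)C)cc1 | intermediate
5 | 2-allyl-4-(triisopropylsilyloxy)phenol | C=CCc1cc(O[Si](C(C)C)(C(C)C)C(C)C)ccc1O | intermediate
6 | tert-butyl 2-bromo-2-methylpropanoate | CC(C)(C)OC(=O)C(C)(C)Br | starting material
7 | tert-butyl 2-[2-allyl-4-(triisopropylsilyloxy)phenoxy]-2-methylpropanoate | C=CCc1cc(O[Si](C(C)C)(C(C)C)C(C)C)ccc1OC(C)(C)C(=O)OC(C)(C)C | intermediate
8 | ozonide of 7: tert-butyl 2-methyl-2-[2-(1,2,4-trioxolan-3-ylmethyl)-4-(triisopropylsilyloxy)phenoxy]propanoate (not isolated) | C1OC(Cc2cc(O[Si](C(C)C)(C(C)C)C(C)C)ccc2OC(C)(C)C(=O)OC(C)(C)C)OO1 | intermediate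
9 | tert-butyl 2-methyl-2-[2-(2-oxoethyl)-4-(triisopropylsilyloxy)phenoxy]propanoate | O=CCc1cc(O[Si](C(C)C)(C(C)C)C(C)C)ccc1OC(C)(C)C(=O)OC(C)(C)C | intermediate
10 | 2-(3-bromopropoxy)tetrahydro-2H-pyran | BrCCCOC1CCCCO1 | starting material
11 | triphenyl[3-(tetrahydro-2H-pyran-2-yloxy)propyl]phosphonium bromide | [Br-].c1ccccc1[P+](c1ccccc1)(c1ccccc1)CCCOC1CCCCO1 | intermediate
12 | 1-(tert-butyldimethylsilyloxy)propan-2-one | CC(=O)CO[Si](C)(C)C(C)(C)C | starting material
13 | triphenyl[3-(tetrahydro-2H-pyran-2-yloxy)propylidene]phosphorane (not isolated) | c1ccccc1P(c1ccccc1)(c1ccccc1)=CCCOC1CCCCO1 | intermediate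
14 | tert-butyldimethyl{[(2Z)-2-methyl-5-(tetrahydro-2H-pyran-2-yloxy)pent-2-en-1-yl]oxy}silane | CC(C)(C)[Si](C)(C)OC/C(C)=C\CCOC1CCCCO1 | intermediate
15 | (3Z)-5-(tert-butyldimethylsilyloxy)-4-methylpent-3-en-1-ol | CC(C)(C)[Si](C)(C)OC/C(C)=C\CCO | intermediate
16 | tert-butyl{[(2Z)-5-iodo-2-methylpent-2-en-1-yl]oxy}dimethylsilane | CC(C)(C)[Si](C)(C)OC/C(C)=C\CCI | intermediate
17 | methyl 2-(diethoxyphosphoryl)acetate | COC(=O)CP(=O)(OCC)OCC | starting material
18 | methyl (5Z)-7-(tert-butyldimethylsilyloxy)-2-(diethoxyphosphoryl)-6-methylhept-5-enoate | CCOP(=O)(OCC)C(CC/C=C(C)\CO[Si](C)(C)C(C)(C)C)C(=O)OC | intermediate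
19 | methyl (2E)-4-{2-[(1-tert-butoxy-2-methyl-1-oxopropan-2-yl)oxy]-5-(triisopropylsilyloxy)phenyl}-2-[(3Z)-5-(tert-butyldimethylsilyloxy)-4-methylpent-3-en-1-yl]but-2-enoate | CC(C)(C)[Si](C)(C)OC/C(C)=C\CC/C(C(=O)OC)=C\Cc1cc(O[Si](C(C)C)(C(C)C)C(C)C)ccc1OC(C)(C)C(=O)OC(C)(C)C | intermediate
20 | trimethylsilyl 2-{2-[(2E,6Z)-8-(tert-butyldimethylsilyloxy)-3-(methoxycarbonyl)-7-methylocta-2,6-dien-1-yl]-4-(triisopropylsilyloxy)phenoxy}-2-methylpropanoate (not isolated) | CC(C)(C)[Si](C)(C)OC/C(C)=C\CC/C(C(=O)OC)=C\Cc1cc(O[Si](C(C)C)(C(C)C)C(C)C)ccc1OC(C)(C)C(=O)O[Si](C)(C)C | intermediate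
21 | 2-{2-[(2E,6Z)-8-(tert-butyldimethylsilyloxy)-3-(methoxycarbonyl)-7-methylocta-2,6-dien-1-yl]-4-(triisopropylsilyloxy)phenoxy}-2-methylpropanoic acid | CC(C)(C)[Si](C)(C)OC/C(C)=C\CC/C(C(=O)OC)=C\Cc1cc(O[Si](C(C)C)(C(C)C)C(C)C)ccc1OC(C)(C)C(=O)O | intermediate
22 | N-acylimidazole of acid 21 (not isolated) | CC(C)(C)[Si](C)(C)OC/C(C)=C\CC/C(C(=O)OC)=C\Cc1cc(O[Si](C(C)C)(C(C)C)C(C)C)ccc1OC(C)(C)C(=O)n1ccnc1 | intermediate
23 | 2-[(allyloxy)carbonyl]-4-{2-[(2E,6Z)-8-(tert-butyldimethylsilyloxy)-3-(methoxycarbonyl)-7-methylocta-2,6-dien-1-yl]-4-(triisopropylsilyloxy)phenoxy}-4-methyl-3-oxopentanoic acid (not isolated) | CC(C)(C)[Si](C)(C)OC/C(C)=C\CC/C(C(=O)OC)=C\Cc1cc(O[Si](C(C)C)(C(C)C)C(C)C)ccc1OC(C)(C)C(=O)C(C(=O)O)C(=O)OCC=C | intermediate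
24 | allyl 4-{2-[(2E,6Z)-8-(tert-butyldimethylsilyloxy)-3-(methoxycarbonyl)-7-methylocta-2,6-dien-1-yl]-4-(triisopropylsilyloxy)phenoxy}-4-methyl-3-oxopentanoate | CC(C)(C)[Si](C)(C)OC/C(C)=C\CC/C(C(=O)OC)=C\Cc1cc(O[Si](C(C)C)(C(C)C)C(C)C)ccc1OC(C)(C)C(=O)CC(=O)OCC=C | intermediate
25 | allyl 4-{2-[(2E,6Z)-8-hydroxy-3-(methoxycarbonyl)-7-methylocta-2,6-dien-1-yl]-4-(triisopropylsilyloxy)phenoxy}-4-methyl-3-oxopentanoate | OC/C(C)=C\CC/C(C(=O)OC)=C\Cc1cc(O[Si](C(C)C)(C(C)C)C(C)C)ccc1OC(C)(C)C(=O)CC(=O)OCC=C | intermediate
26 | allyl 4-{2-[(2E,6Z)-3-(methoxycarbonyl)-7-methyl-8-(methylsulfonyloxy)octa-2,6-dien-1-yl]-4-(triisopropylsilyloxy)phenoxy}-4-methyl-3-oxopentanoate (not isolated) | CS(=O)(=O)OC/C(C)=C\CC/C(C(=O)OC)=C\Cc1cc(O[Si](C(C)C)(C(C)C)C(C)C)ccc1OC(C)(C)C(=O)CC(=O)OCC=C | intermediate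
27 | allyl 4-{2-[(2E,6Z)-8-chloro-3-(methoxycarbonyl)-7-methylocta-2,6-dien-1-yl]-4-(triisopropylsilyloxy)phenoxy}-4-methyl-3-oxopentanoate | ClC/C(C)=C\CC/C(C(=O)OC)=C\Cc1cc(O[Si](C(C)C)(C(C)C)C(C)C)ccc1OC(C)(C)C(=O)CC(=O)OCC=C | intermediate
28 | allyl 4-{2-[(2E,6Z)-8-iodo-3-(methoxycarbonyl)-7-methylocta-2,6-dien-1-yl]-4-(triisopropylsilyloxy)phenoxy}-4-methyl-3-oxopentanoate (not isolated) | IC/C(C)=C\CC/C(C(=O)OC)=C\Cc1cc(O[Si](C(C)C)(C(C)C)C(C)C)ccc1OC(C)(C)C(=O)CC(=O)OCC=C | intermediate
29 | macrocyclic allyl β-ketoester; ring path aryl C–O–C(CH3)2–C(=O)–CH(CO2CH2CH=CH2)–CH2–C(CH3)=CH–CH2–CH2–C(CO2CH3)=CH–CH2–aryl C, with (Z)-methyl alkene, (E)-enoate, aryl OSi(iPr)3 para to the ring oxygen, racemic at the ester-bearing CH | C/C1=C/CC/C(C(=O)OC)=C\Cc2cc(O[Si](C(C)C)(C(C)C)C(C)C)ccc2OC(C)(C)C(=O)C(C(=O)OCC=C)C1 | intermediate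
30 | macrocyclic β-keto acid, as 29 with CO2H in place of the allyl ester (not isolated) | C/C1=C/CC/C(C(=O)OC)=C\Cc2cc(O[Si](C(C)C)(C(C)C)C(C)C)ccc2OC(C)(C)C(=O)C(C(=O)O)C1 | intermediate
31 | macrocyclic ketone; ring path aryl C–O–C(CH3)2–C(=O)–CH2–CH2–C(CH3)=CH–CH2–CH2–C(CO2CH3)=CH–CH2–aryl C, with (Z)-methyl alkene, (E)-enoate, aryl OSi(iPr)3 | C/C1=C/CC/C(C(=O)OC)=C\Cc2cc(O[Si](C(C)C)(C(C)C)C(C)C)ccc2OC(C)(C)C(=O)CC1 | intermediate
32 | (R)-carbinol: as 31 with (R)-CH(OH) in place of C=O (methyl ester and triisopropylsilyl ether of the target) | C/C1=C/CC/C(C(=O)OC)=C\Cc2cc(O[Si](C(C)C)(C(C)C)C(C)C)ccc2OC(C)(C)[C@H](O)CC1 | intermediate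
33 | target | C/C1=C/CC/C(C(=O)O)=C\Cc2cc(O)ccc2OC(C)(C)[C@H](O)CC1 | target

**Step count and risks**

Total steps: 19. Longest linear sequence: 14 steps (steps 1–5 and then 11–19; the side-chain branch, steps 6–10 and then 11–19, is equally long).

Steps most likely to fail:

Step 16. Ring closure may lose to intermolecular alkylation (oligomers) or to O-alkylation of the ambident enolate, and prolonged contact with carbonate may strip the aryl silyl group, after which the phenoxide alkylates. The fallback keeps the same bond and ring but changes the activating group and the way it is removed; it sets out from acid 21 and comes back at ketone 31, replacing steps 13–17. Acid 21 would be activated with CDI to acyl imidazole 22 and treated with two equivalents of LiCH2SO2Ph (from methyl phenyl sulfone and n-BuLi, THF, −78 °C) to give the β-keto sulfone F1. AcOH/THF/H2O would free the allylic alcohol F2, and MsCl, 2,4,6-collidine and LiCl in DMF would take it through the mesylate F3 to the allylic chloride F4. Cs2CO3 in MeCN under slow addition would then close the ring to the macrocyclic α-sulfonyl ketone F5; the sulfone-stabilised anion is a softer, purely carbon-centred nucleophile of the kind long used in macrocyclic alkylations. Al(Hg) in aqueous THF would remove the sulfonyl group to give 31.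

Step 11. The arylacetaldehyde may enolise and self-condense, the new double bond may drift into conjugation with the arene under basic conditions, and the E/Z selectivity of an α-alkylated phosphonoacetate may be only moderate. The fallback replaces the phosphonate anion by a neutral stabilised ylide; it sets out from iodide 16 (with aldehyde 9) and comes back at enoate 19, replacing steps 10 and 11. Iodide 16 would be heated in MeCN with two equivalents of methyl (triphenylphosphoranylidene)acetate; the first equivalent is C-alkylated to the phosphonium iodide F6 and the second deprotonates it (transylidation) to the α-substituted ester ylide F7. Wittig reaction of F7 with 9 in toluene at 80 °C, base-free, should then give 19 with the high E-selectivity usual for α-substituted ester ylides.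

Step 18. Facial selectivity may be poor if the conformation of the macrocycle or coordination of the aryloxy oxygen to boron overrides the steric discrimination of the catalyst, and the hindered ketone may react sluggishly at low temperature. The fallback gives up catalytic control for a stoichiometric chiral chloroborane; it sets out from ketone 31 and comes back at alcohol 32 without any new compound. Ketone 31 would be reduced with (+)-Ipc2BCl (B-chlorodiisopinocampheylborane from (−)-α-pinene) in THF at rt, followed by diethanolamine work-up. The hydride is transferred from an isopinocampheyl group through a six-membered boat-like transition state that distinguishes a tert-alkyl from a primary alkyl substituent very well and is known to serve hindered ketones; this enantiomer of the reagent should give the (R)-carbinol, and alkenes and esters are not touched.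

Further compounds
F1 | step 16 | methyl (2E)-2-[(3Z)-5-(tert-butyldimethylsilyloxy)-4-methylpent-3-en-1-yl]-4-{2-{[2-methyl-3-oxo-4-(phenylsulfonyl)butan-2-yl]oxy}-5-(triisopropylsilyloxy)phenyl}but-2-enoate | CC(C)(C)[Si](C)(C)OC/C(C)=C\CC/C(C(=O)OC)=C\Cc1cc(O[Si](C(C)C)(C(C)C)C(C)C)ccc1OC(C)(C)C(=O)CS(=O)(=O)c1ccccc1
F2 | step 16 | methyl (2E)-2-[(3Z)-5-hydroxy-4-methylpent-3-en-1-yl]-4-{2-{[2-methyl-3-oxo-4-(phenylsulfonyl)butan-2-yl]oxy}-5-(triisopropylsilyloxy)phenyl}but-2-enoate | OC/C(C)=C\CC/C(C(=O)OC)=C\Cc1cc(O[Si](C(C)C)(C(C)C)C(C)C)ccc1OC(C)(C)C(=O)CS(=O)(=O)c1ccccc1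
F3 | step 16 | methyl (2E)-2-[(3Z)-4-methyl-5-(methylsulfonyloxy)pent-3-en-1-yl]-4-{2-{[2-methyl-3-oxo-4-(phenylsulfonyl)butan-2-yl]oxy}-5-(triisopropylsilyloxy)phenyl}but-2-enoate | CS(=O)(=O)OC/C(C)=C\CC/C(C(=O)OC)=C\Cc1cc(O[Si](C(C)C)(C(C)C)C(C)C)ccc1OC(C)(C)C(=O)CS(=O)(=O)c1ccccc1
F4 | step 16 | methyl (2E)-2-[(3Z)-5-chloro-4-methylpent-3-en-1-yl]-4-{2-{[2-methyl-3-oxo-4-(phenylsulfonyl)butan-2-yl]oxy}-5-(triisopropylsilyloxy)phenyl}but-2-enoate | ClC/C(C)=C\CC/C(C(=O)OC)=C\Cc1cc(O[Si](C(C)C)(C(C)C)C(C)C)ccc1OC(C)(C)C(=O)CS(=O)(=O)c1ccccc1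
F5 | step 16 | macrocyclic α-(phenylsulfonyl) ketone, as 29 with SO2Ph in place of the allyl ester | C/C1=C/CC/C(C(=O)OC)=C\Cc2cc(O[Si](C(C)C)(C(C)C)C(C)C)ccc2OC(C)(C)C(=O)C(S(=O)(=O)c2ccccc2)C1
F6 | step 11 | [(5Z)-7-(tert-butyldimethylsilyloxy)-1-methoxy-6-methyl-1-oxohept-5-en-2-yl]triphenylphosphonium iodide | [I-].COC(=O)C(CC/C=C(C)\CO[Si](C)(C)C(C)(C)C)[P+](c1ccccc1)(c1ccccc1)c1ccccc1
F7 | step 11 | methyl (5Z)-7-(tert-butyldimethylsilyloxy)-6-methyl-2-(triphenyl-λ5-phosphanylidene)hept-5-enoate | COC(=O)C(CC/C=C(C)\CO[Si](C)(C)C(C)(C)C)=P(c1ccccc1)(c1ccccc1)c1ccccc1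
F0 | step 18 | none | none
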